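**Retrosynthetic overview** (flavan numbering: O1, C2–C4, C4a, C5–C8, C8a; ring B primed; α = face of the 2-aryl group)
1. The target is epioritin-(4β→6)-epimesquitol-4β-ol. Removing the lower C4–OH (late benzylic hydroxylation) and cutting C4(upper)–C6(lower) (flavan-4-yl cation plus lower ring A) leaves two (2R,3R)-2,3-cis-flavan-3-ols that differ only at C3'.
2. Both halves come from one monomer with Br at C3'. Br → OBn gives the lower (catechol) half, and Br → H in the last hydrogenolysis gives the upper (4-hydroxyphenyl) half.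
3. The monomer's pyran ring O1–C2–C3–C4–C4a–C8a is made by expanding the five-membered ring O1–C2–C3–C4a–C8a of a cis-2-aryl-3-(hydroxymethyl)-2,3-dihydrobenzofuran. Ring A shifts from C3 to the exocyclic CH2 (the future C4), and water enters at C3 with inversion.
4. Enabling feature: in the pyrogallol-type ring A the migrating carbon C4a is para to O7 and ortho to O1, so it bridges as a well-stabilised phenonium ion. The cis-dihydrobenzofuran is the product type that an enantioselective Rh-carbene 1,5 C–H insertion delivers best.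
5. Ring order: dihydrofuran ring (C–H insertion) → pyran ring (expansion, serves both halves) → union of the halves → lower C4–OH → global deprotection.

Key step: step 9

Assumption: Rh2(R-PTTL)4 is taken to give the (2S,3R)-cis ester of step 7; if the sense of induction is opposite, the enantiomeric catalyst is used and nothing else changes.

Step 1
Reactants: 1 2',3',4'-trihydroxyacetophenone
Product: 2 1-[3,4-bis(benzyloxy)-2-hydroxyphenyl]ethanone
Conditions: BnBr (2.1 equiv), K2CO3, acetone, reflux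
Reagents that add atoms: benzyl bromide, BrCc1ccccc1
Why: Williamson etherification in which the 2-OH, hydrogen-bonded to the acetyl C=O and flanked on both sides, should stay free.

Step 2
Reactants: 3 4-(benzyloxy)-3-bromobenzaldehyde
Product: 4 [4-(benzyloxy)-3-bromophenyl]methanol
Conditions: NaBH4, MeOH, 0 °C
Reagents that add atoms: none
Why: Borohydride reduction of an aromatic aldehyde, which leaves the aryl bromide and the benzyl ether untouched.

Step 3
Reactants: 4 [4-(benzyloxy)-3-bromophenyl]methanol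
Product: 5 1-(benzyloxy)-2-bromo-4-(bromomethyl)benzene
Conditions: PBr3, CH2Cl2, 0 °C
Reagents that add atoms: phosphorus tribromide, BrP(Br)Br
Why: Standard SN2 conversion of a primary benzylic alcohol into the bromide through its phosphite ester.

Step 4
Reactants: 2 1-[3,4-bis(benzyloxy)-2-hydroxyphenyl]ethanone; 5 1-(benzyloxy)-2-bromo-4-(bromomethyl)benzene
Product: 6 1-[3,4-bis(benzyloxy)-2-{[4-(benzyloxy)-3-bromophenyl]methoxy}phenyl]ethanone
Conditions: K2CO3, Bu4NI (cat.), DMF, 60 °C
Reagents that add atoms: none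
Why: Williamson etherification of the remaining chelated phenol with a reactive benzylic bromide under more forcing conditions, which installs O1–CH2–ring B.

Step 5
Reactants: 6 1-[3,4-bis(benzyloxy)-2-{[4-(benzyloxy)-3-bromophenyl]methoxy}phenyl]ethanone
Product: 8 methyl 2-[3,4-bis(benzyloxy)-2-{[4-(benzyloxy)-3-bromophenyl]methoxy}phenyl]-2-oxoacetate, via arylglyoxylic acid 7 (not isolated)
Conditions: SeO2, pyridine, 100 °C; filter; then MeI, K2CO3, DMF, rt
Reagents that add atoms: selenium dioxide, O=[Se]=O; methyl iodide, CI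
Why: Riley oxidation of the aryl methyl ketone to the glyoxylic acid in a basic medium (which spares the acid-labile p-alkoxybenzyl aryl ether), followed by carboxylate alkylation.

Step 6
Reactants: 8 methyl 2-[3,4-bis(benzyloxy)-2-{[4-(benzyloxy)-3-bromophenyl]methoxy}phenyl]-2-oxoacetate
Product: 10 methyl 2-[3,4-bis(benzyloxy)-2-{[4-(benzyloxy)-3-bromophenyl]methoxy}phenyl]-2-diazoacetate, via tosylhydrazone 9 (not isolated)
Conditions: TsNHNH2, toluene, 70 °C; then DBU, CH2Cl2, 0 °C to rt
Reagents that add atoms: p-toluenesulfonyl hydrazide, Cc1ccc(cc1)S(=O)(=O)NN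
Why: Hydrazone formation and Bamford–Stevens-type base-induced loss of sulfinate is the standard route from aryl glyoxylates to aryldiazoacetates.

Step 7
Reactants: 10 methyl 2-[3,4-bis(benzyloxy)-2-{[4-(benzyloxy)-3-bromophenyl]methoxy}phenyl]-2-diazoacetate
Product: 11 methyl (2S,3R)-6,7-bis(benzyloxy)-2-[4-(benzyloxy)-3-bromophenyl]-2,3-dihydro-1-benzofuran-3-carboxylate (2,3-cis)
Conditions: Rh2(R-PTTL)4 (1 mol %), toluene, −60 °C
Reagents that add atoms: none
Why: Enantioselective intramolecular Rh-carbene 1,5 C–H insertion into the only reachable benzylic ether C–H closes the five-membered ring, with the chiral carboxylate catalyst setting C2 and C3 together and favouring the kinetic cis isomer.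

Step 8
Reactants: 11 methyl (2S,3R)-6,7-bis(benzyloxy)-2-[4-(benzyloxy)-3-bromophenyl]-2,3-dihydro-1-benzofuran-3-carboxylate
Product: 12 {(2S,3S)-6,7-bis(benzyloxy)-2-[4-(benzyloxy)-3-bromophenyl]-2,3-dihydro-1-benzofuran-3-yl}methanol (2,3-cis)
Conditions: DIBAL-H (3 equiv), CH2Cl2, −78 to −20 °C; aq. Rochelle salt
Reagents that add atoms: none
Why: Ester reduction with a weakly basic hydride at low temperature should outrun cis-to-trans epimerisation at C3.

Step 9
Reactants: 12 {(2S,3S)-6,7-bis(benzyloxy)-2-[4-(benzyloxy)-3-bromophenyl]-2,3-dihydro-1-benzofuran-3-yl}methanol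
Product: 15 (2R,3R)-7,8-bis(benzyloxy)-2-[4-(benzyloxy)-3-bromophenyl]chroman-3-ol (2,3-cis), via primary triflate 13 (not isolated), via phenonium triflate 14 (not isolated)
Conditions: Tf2O (1.1 equiv), 2,6-di-tert-butyl-4-methylpyridine (3 equiv), CH2Cl2, −78 °C; then THF–H2O (4:1), −78 to 0 °C
Reagents that add atoms: water, O; trifluoromethanesulfonic anhydride, O=S(=O)(OS(=O)(=O)C(F)(F)F)C(F)(F)F (its atoms stay only in 13 and 14)
Why: Proposed new method: O-triflation makes the exocyclic CH2OH a primary leaving group that cannot ionise unaided, so ring A assists through its ipso carbon C4a (Ar1-3 participation, a 3-exo-tet closure) and gives the spiro-cyclopropane phenonium ion 14, in which C4a bridges C3 and the former CH2 on the α-face. Water then opens the C3–C4a bond, the fusion bond of the strained 5/3 bicycle, from the rear, so the CH2 stays on C4a as C4 and the ring O1–C2–C3–C4a–C8a becomes the pyran ring O1–C2–C3–C4–C4a–C8a without any end-to-end cyclisation. The closest known reaction type is the phenonium-assisted Wagner–Meerwein (Demjanov-type) ring expansion of benzocycloalkylmethyl sulfonates and amines (1-indanylmethyl to 2-tetralyl, 9-fluorenylmethanol to phenanthrene), which has not been shown on 2-aryl-2,3-dihydrobenzofuran-3-ylmethanols. C3 is the only stereocentre touched: inversion there puts the new OH on the face that carried the CH2 group, so the cis relation of step 7 is copied into the (2R,3R)-2,3-cis flavan-3-ol, and C2 is not involved. The step needs A-ring migration to beat the 1,2-hydride shift from C3 (which would end in a 3-methylbenzofuran), migration of ring B from C2, and attack of water at the primary carbon; the para-O7 and ortho-O1 donors on C4a, the deactivating 3'-Br on ring B, the hindered base, the low temperature and the strain released by cleaving the fusion bond are meant to secure this.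

Step 10
Reactants: 15 (2R,3R)-7,8-bis(benzyloxy)-2-[4-(benzyloxy)-3-bromophenyl]chroman-3-ol
Product: 16 (2R,3R)-7,8-bis(benzyloxy)-2-[3,4-bis(benzyloxy)phenyl]chroman-3-ol (tetra-O-benzylepimesquitol)
Conditions: BnOH, tBuBrettPhos Pd G3 (3 mol %), Cs2CO3, toluene, 90 °C
Reagents that add atoms: benzyl alcohol, OCc1ccccc1
Why: Pd-catalysed C–O cross-coupling (Buchwald–Hartwig etherification) of the aryl bromide with a primary alcohol, which should outcompete the hindered secondary 3-OH and touches no stereocentre.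

Step 11
Reactants: 15 (2R,3R)-7,8-bis(benzyloxy)-2-[4-(benzyloxy)-3-bromophenyl]chroman-3-ol
Product: 17 (2R,3R,4S)-7,8-bis(benzyloxy)-2-[4-(benzyloxy)-3-bromophenyl]-4-(2-ethoxyethoxy)chroman-3-ol (4β-alkoxy, 3,4-trans)
Conditions: DDQ (2 equiv), EtOCH2CH2OH (10 equiv), CH2Cl2, rt
Reagents that add atoms: 2-ethoxyethanol, CCOCCO
Why: DDQ abstracts hydride from C4 (benzylic, para to 7-OBn) and the alcohol traps the flavan-4-yl cation from the β-face, anti to the 3-OH and the 2-aryl group, while the 3'-Br makes the competing C2–H less reactive.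

Step 12
Reactants: 17 (2R,3R,4S)-7,8-bis(benzyloxy)-2-[4-(benzyloxy)-3-bromophenyl]-4-(2-ethoxyethoxy)chroman-3-ol; 16 (2R,3R)-7,8-bis(benzyloxy)-2-[3,4-bis(benzyloxy)phenyl]chroman-3-ol
Product: 18 hepta-O-benzyl-3'-bromoepioritin-(4β→6)-epimesquitol (upper unit 2,3-cis-3,4-trans, lower unit 2,3-cis with C4H2)
Conditions: 16 (3 equiv, excess recovered), TMSOTf (1 equiv), CH2Cl2, −78 to −40 °C
Reagents that add atoms: none
Why: Lewis-acid ionisation of the 4-alkoxy group and Friedel–Crafts alkylation at C6 of 16 (para to O1, ortho to O7), with β-face attack on the 2,3-cis cation setting the upper C4 trans to the 3-OH.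

Step 13
Reactants: 18 hepta-O-benzyl-3'-bromoepioritin-(4β→6)-epimesquitol
Product: 19 hepta-O-benzyl-3'-bromoepioritin-(4β→6)-epimesquitol-4β-ol (lower unit 2,3-cis-3,4-trans)
Conditions: DDQ (1.5 equiv), CH2Cl2–H2O (10:1), 0 °C
Reagents that add atoms: water, O
Why: DDQ benzylic oxidation should pick the lower C4, whose axial C–H overlaps with the most electron-rich ring, whereas the upper C4–H lies near the plane of its ring A because the 4β-aryl group is axial, and water then adds from the β-face.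

Step 14
Reactants: 19 hepta-O-benzyl-3'-bromoepioritin-(4β→6)-epimesquitol-4β-ol
Product: 20 epioritin-(4β→6)-epimesquitol-4β-ol (CNP0275688.1)
Conditions: H2 (1 atm), Pd(OH)2/C, Et3N (1.2 equiv), THF–MeOH–H2O, rt
Reagents that add atoms: none
Why: Hydrogenolysis of the seven aryl benzyl ethers and hydrodebromination of C3' in one operation, with Et3N binding HBr and suppressing acid-promoted hydrogenolysis of the lower C4–OH.

**Compound list**
1 | 2',3',4'-trihydroxyacetophenone | CC(=O)c1ccc(O)c(O)c1O | starting material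
2 | 1-[3,4-bis(benzyloxy)-2-hydroxyphenyl]ethanone | CC(=O)c1ccc(OCc2ccccc2)c(OCc2ccccc2)c1O | intermediate
3 | 4-(benzyloxy)-3-bromobenzaldehyde | O=Cc1ccc(OCc2ccccc2)c(Br)c1 | starting material
4 | [4-(benzyloxy)-3-bromophenyl]methanol | OCc1ccc(OCc2ccccc2)c(Br)c1 | intermediate
5 | 1-(benzyloxy)-2-bromo-4-(bromomethyl)benzene | BrCc1ccc(OCc2ccccc2)c(Br)c1 | intermediate
6 | aryl methyl ketone with O1–CH2–ring B ether | CC(=O)c1ccc(OCc2ccccc2)c(OCc2ccccc2)c1OCc1ccc(OCc2ccccc2)c(Br)c1 | intermediate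
7 | arylglyoxylic acid | OC(=O)C(=O)c1ccc(OCc2ccccc2)c(OCc2ccccc2)c1OCc1ccc(OCc2ccccc2)c(Br)c1 | intermediate
8 | methyl arylglyoxylate | COC(=O)C(=O)c1ccc(OCc2ccccc2)c(OCc2ccccc2)c1OCc1ccc(OCc2ccccc2)c(Br)c1 | intermediate
9 | tosylhydrazone of 8 | COC(=O)C(=NNS(=O)(=O)c1ccc(C)cc1)c1ccc(OCc2ccccc2)c(OCc2ccccc2)c1OCc1ccc(OCc2ccccc2)c(Br)c1 | intermediate
10 | methyl aryldiazoacetate | COC(=O)C(=[N+]=[N-])c1ccc(OCc2ccccc2)c(OCc2ccccc2)c1OCc1ccc(OCc2ccccc2)c(Br)c1 | intermediate
11 | (2S,3R)-cis-dihydrobenzofuran ester | COC(=O)[C@@H]1c2ccc(OCc3ccccc3)c(OCc3ccccc3)c2O[C@@H]1c1ccc(OCc2ccccc2)c(Br)c1 | intermediate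
12 | (2S,3S)-cis-dihydrobenzofuran-3-ylmethanol | OC[C@@H]1c2ccc(OCc3ccccc3)c(OCc3ccccc3)c2O[C@@H]1c1ccc(OCc2ccccc2)c(Br)c1 | intermediate
13 | primary triflate of 12 | FC(F)(F)S(=O)(=O)OC[C@@H]1c2ccc(OCc3ccccc3)c(OCc3ccccc3)c2O[C@@H]1c1ccc(OCc2ccccc2)c(Br)c1 | intermediate
14 | phenonium (spiro[2.5]octadienyl) triflate, drawn as the O7-oxocarbenium form | C1[C@H]2[C@@H](c3ccc(OCc4ccccc4)c(Br)c3)OC3=C(OCc4ccccc4)C(=[O+]Cc4ccccc4)C=C[C@]123.[O-]S(=O)(=O)C(F)(F)F | intermediate
15 | (2R,3R)-3'-bromo-tri-O-benzylepioritin (common monomer) | Brc1cc(ccc1OCc1ccccc1)[C@H]1Oc2c(ccc(OCc3ccccc3)c2OCc2ccccc2)C[C@H]1O | intermediate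
16 | (2R,3R)-tetra-O-benzylepimesquitol | C(c1ccccc1)Oc1ccc(cc1OCc1ccccc1)[C@H]1Oc2c(ccc(OCc3ccccc3)c2OCc2ccccc2)C[C@H]1O | intermediate
17 | (2R,3R,4S)-4β-(2-ethoxyethoxy) derivative of 15 | Brc1cc(ccc1OCc1ccccc1)[C@H]1Oc2c(ccc(OCc3ccccc3)c2OCc2ccccc2)[C@H](OCCOCC)[C@H]1O | intermediate
18 | protected (4β→6) dimer, lower C4H2 | O(Cc5ccccc5)c1c(Br)cc([C@H]2Oc3c(ccc(OCc5ccccc5)c3OCc5ccccc5)[C@H](c3cc4c(c(OCc5ccccc5)c3OCc5ccccc5)O[C@H](c3ccc(OCc5ccccc5)c(OCc5ccccc5)c3)[C@H](O)C4)[C@H]2O)cc1 | intermediate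
19 | protected (4β→6) dimer, lower 4β-OH | O(Cc5ccccc5)c1c(Br)cc([C@H]2Oc3c(ccc(OCc5ccccc5)c3OCc5ccccc5)[C@H](c3cc4c(c(OCc5ccccc5)c3OCc5ccccc5)O[C@H](c3ccc(OCc5ccccc5)c(OCc5ccccc5)c3)[C@H](O)[C@H]4O)[C@H]2O)cc1 | intermediate
20 | epioritin-(4β→6)-epimesquitol-4β-ol, upper (2R,3R,4S), lower (2R,3R,4S) | Oc1ccc([C@H]2Oc3c(ccc(O)c3O)[C@H](c3cc4c(c(O)c3O)O[C@H](c3ccc(O)c(O)c3)[C@H](O)[C@H]4O)[C@H]2O)cc1 | target

**Totals:** 14 steps; longest linear sequence 12 steps (steps 2–9, then 10 or 11, then 12–14).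

**Steps most likely to fail**

Step 9. The primary triflate may collapse by a hydride shift and proton loss to the aromatic 3-methylbenzofuran, water may return at the primary carbon, or ring B may migrate.
- The fallback sets out from 11, returns at 15, and keeps the ring expansion but drives it with a hydroxyl push through a C3 ketone.
- Enolisation of 11 (KHMDS, THF, −78 °C) and hydroxylation with 2-(phenylsulfonyl)-3-phenyloxaziridine, anti to the 2-aryl group, should give the tertiary α-hydroxy ester F1.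
- Ammonolysis (NH3, MeOH) should give the hydroxy amide F2, and BH3·THF the 1,2-amino alcohol F3.
- Diazotisation (NaNO2, aq. AcOH, 0 °C) should trigger a Tiffeneau–Demjanov ring expansion with migration of the electron-rich ring A to give the flavan-3-one F4.
- L-Selectride (THF, −78 °C), the established reagent for turning flavan-3-ones into 2,3-cis-flavan-3-ols, should then return 15.

Step 12. The 7,8-dioxygenated ring A is only a moderate nucleophile, so the cation from 17 may be consumed by self-condensation at its own C6 or by O-alkylation.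
- The fallback sets out from 15, returns at 20, and blocks the competing position.
- NBS (CH2Cl2, −78 °C) should brominate C6 of 15 to give the 6,3'-dibromide F5.
- DDQ with 2-ethoxyethanol should give the capped electrophile F6.
- Near-equimolar coupling with 16 (BF3·OEt2, CH2Cl2, −78 °C) should give the 6-bromo dimer F7.
- DDQ in CH2Cl2–H2O should give the 4β-alcohol F8.
- The conditions of step 14 with extra Et3N should remove both bromines and all benzyl groups to give 20.

Step 13. Hydride abstraction may occur at the upper C4–H or at a C2–H, or the new alcohol may be over-oxidised to the ketone.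
- The fallback sets out from 16 and 17, returns at 20, and installs the lower C4 oxygen before the union under orthogonal (soft versus hard) activation.
- DDQ and BnOH on 16 should give the 4β-benzyl ether F9.
- Exchange of 17 with BnSH (BF3·OEt2, CH2Cl2, −20 °C) should give the 4β-benzyl sulfide F10.
- AgBF4 (THF, 0 °C) should ionise only the C–S bond of F10 in the presence of F9 and give the dimer F11.
- The conditions of step 14 should then convert F11 into 20.

**Further compounds**
F1 | step 9 | methyl 3β-hydroxy-2,3-dihydrobenzofuran-3-carboxylate (OH trans to the 2-aryl group) | COC(=O)[C@]1(O)c2ccc(OCc3ccccc3)c(OCc3ccccc3)c2O[C@@H]1c1ccc(OCc2ccccc2)c(Br)c1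
F2 | step 9 | corresponding primary hydroxy amide | NC(=O)[C@]1(O)c2ccc(OCc3ccccc3)c(OCc3ccccc3)c2O[C@@H]1c1ccc(OCc2ccccc2)c(Br)c1
F3 | step 9 | 3-(aminomethyl)-2,3-dihydrobenzofuran-3-ol | NC[C@]1(O)c2ccc(OCc3ccccc3)c(OCc3ccccc3)c2O[C@@H]1c1ccc(OCc2ccccc2)c(Br)c1
F4 | step 9 | (2R)-7,8-bis(benzyloxy)-2-[4-(benzyloxy)-3-bromophenyl]chroman-3-one | O=C1Cc2ccc(OCc3ccccc3)c(OCc3ccccc3)c2O[C@@H]1c1ccc(OCc2ccccc2)c(Br)c1
F5 | step 12 | 6-bromo derivative of 15 | Brc1cc(ccc1OCc1ccccc1)[C@H]1Oc2c(cc(Br)c(OCc3ccccc3)c2OCc2ccccc2)C[C@H]1O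
F6 | step 12 | 6-bromo-4β-(2-ethoxyethoxy) electrophile | Brc1cc(ccc1OCc1ccccc1)[C@H]1Oc2c(cc(Br)c(OCc3ccccc3)c2OCc2ccccc2)[C@H](OCCOCC)[C@H]1O
F7 | step 12 | protected dimer with upper 6-Br, lower C4H2 | O(Cc5ccccc5)c1c(Br)cc([C@H]2Oc3c(cc(Br)c(OCc5ccccc5)c3OCc5ccccc5)[C@H](c3cc4c(c(OCc5ccccc5)c3OCc5ccccc5)O[C@H](c3ccc(OCc5ccccc5)c(OCc5ccccc5)c3)[C@H](O)C4)[C@H]2O)cc1
F8 | step 12 | protected dimer with upper 6-Br, lower 4β-OH | O(Cc5ccccc5)c1c(Br)cc([C@H]2Oc3c(cc(Br)c(OCc5ccccc5)c3OCc5ccccc5)[C@H](c3cc4c(c(OCc5ccccc5)c3OCc5ccccc5)O[C@H](c3ccc(OCc5ccccc5)c(OCc5ccccc5)c3)[C@H](O)[C@H]4O)[C@H]2O)cc1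
F9 | step 13 | 4β-benzyloxy derivative of 16 | C(c1ccccc1)Oc1ccc(cc1OCc1ccccc1)[C@H]1Oc2c(ccc(OCc3ccccc3)c2OCc2ccccc2)[C@H](OCc2ccccc2)[C@H]1O
F10 | step 13 | 4β-benzylsulfanyl derivative of 15 | Brc1cc(ccc1OCc1ccccc1)[C@H]1Oc2c(ccc(OCc3ccccc3)c2OCc2ccccc2)[C@H](SCc2ccccc2)[C@H]1O
F11 | step 13 | protected dimer with lower 4β-OBn | O(Cc5ccccc5)c1c(Br)cc([C@H]2Oc3c(ccc(OCc5ccccc5)c3OCc5ccccc5)[C@H](c3cc4c(c(OCc5ccccc5)c3OCc5ccccc5)O[C@H](c3ccc(OCc5ccccc5)c(OCc5ccccc5)c3)[C@H](O)[C@H]4OCc5ccccc5)[C@H]2O)cc1
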